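**Assumption:** the target stereocentre is S by CIP (the CH2–CMe2 branch outranks the CH2–C(Me)= branch). Cb = N,N-diisopropylcarbamoyl. Ring locants: C1 carbinol carbon, C3 methyl-bearing olefin carbon, C7 methylidene-bearing carbon, C10 CMe2.

## Retrosynthetic overview

1. Ester C–O bond last: Mitsunobu inversion of the (R)-macrocyclic alcohol 14 with unprotected vanillic acid 15.
2. The only ring built is the 11-membered carbocycle (the arene is bought). It is closed late at C7–C8 by intramolecular Heck reaction of enol triflate 12, which also creates the exo-methylene/(E)-diene.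
3. Key C1–C2 bond: a reversed-polarity α-oxy carbanion (sparteine-lithiated carbamate 8, the carbinol carbon as nucleophile) is alkylated by the (E)-allylic bromide 4. This sets the only stereocentre directly.
4. Fragments: carbamate 7 from methyl 3,3-dimethylpent-4-enoate; bromide 4 from sulcatone by ketalisation, (E)-selective SeO2 allylic oxidation and Appel bromination.

## Route

**Step 1**
Reactants: 1 6-methylhept-5-en-2-one (sulcatone)
Product: 2 2-methyl-2-(4-methylpent-3-en-1-yl)-1,3-dioxolane
Conditions: HOCH2CH2OH, p-TsOH (cat.), benzene, reflux, Dean–Stark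
Reagents that add atoms: ethylene glycol, OCCO
Why: Acid-catalysed ketalisation with azeotropic water removal masks the ketone as a dioxolane that is inert to the organolithium chemistry of step 6.

**Step 2**
Reactants: 2 2-methyl-2-(4-methylpent-3-en-1-yl)-1,3-dioxolane
Product: 3 (2E)-2-methyl-5-(2-methyl-1,3-dioxolan-2-yl)pent-2-en-1-ol
Conditions: SeO2 (0.3 equiv), t-BuOOH (3 equiv), CH2Cl2, 0 °C → rt
Reagents that add atoms: selenium dioxide, O=[Se]=O (oxygen carrier); tert-butyl hydroperoxide, CC(C)(C)OO (terminal oxygen source)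
Why: Catalytic SeO2 allylic oxidation (ene reaction, then 2,3-sigmatropic shift) hydroxylates only the (E)-methyl group of the trisubstituted olefin, which fixes the E geometry of the later ring olefin.

**Step 3**
Reactants: 3 (2E)-2-methyl-5-(2-methyl-1,3-dioxolan-2-yl)pent-2-en-1-ol
Product: 4 2-[(3E)-5-bromo-4-methylpent-3-en-1-yl]-2-methyl-1,3-dioxolane
Conditions: CBr4, PPh3, CH2Cl2, 0 °C
Reagents that add atoms: carbon tetrabromide, BrC(Br)(Br)Br
Why: Appel bromination converts the primary allylic alcohol into the bromide under neutral conditions, so the ketal and the E olefin are untouched.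

**Step 4**
Reactants: 5 methyl 3,3-dimethylpent-4-enoate
Product: 6 3,3-dimethylpent-4-en-1-ol
Conditions: LiAlH4, Et2O, 0 °C → rt
Reagents that add atoms: none
Why: Hydride reduction of the ester gives the primary alcohol while the isolated alkene is inert.

**Step 5**
Reactants: 6 3,3-dimethylpent-4-en-1-ol
Product: 7 3,3-dimethylpent-4-en-1-yl N,N-diisopropylcarbamate
Conditions: CbCl, Et3N, CH2Cl2, reflux
Reagents that add atoms: N,N-diisopropylcarbamoyl chloride, CC(C)N(C(C)C)C(Cl)=O
Why: O-Carbamoylation installs the hindered carbamate that directs and dipole-stabilises α-lithiation and resists attack at its own carbonyl.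

**Step 6**
Reactants: 7 3,3-dimethylpent-4-en-1-yl N,N-diisopropylcarbamate; 4 2-[(3E)-5-bromo-4-methylpent-3-en-1-yl]-2-methyl-1,3-dioxolane
Product: 10 (5R,7E)-3,3,7-trimethyl-11-oxododeca-1,7-dien-5-yl N,N-diisopropylcarbamate, via lithiated carbamate 8 (not isolated), via ketal carbamate 9 (not isolated)
Conditions: s-BuLi (1.3 equiv), (+)-sparteine (1.3 equiv), Et2O, −78 °C, 5 h; then 4 (1.2 equiv), −78 → −30 °C; then 1 M HCl, THF, rt
Reagents that add atoms: water, O
Why: Hoppe asymmetric deprotonation with s-BuLi/(+)-sparteine removes the pro-R hydrogen to give a configurationally stable, chelated α-carbamoyloxy organolithium (the carbinol carbon, normally an electrophilic carbonyl carbon, used as a nucleophile), which displaces the primary (E)-allylic bromide by SN2 with retention at the carbanion and so sets C5 as R (about 95:5 er expected) with the olefin geometry intact, before the acidic work-up hydrolyses the dioxolane.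

**Step 7**
Reactants: 10 (5R,7E)-3,3,7-trimethyl-11-oxododeca-1,7-dien-5-yl N,N-diisopropylcarbamate
Product: 12 (5E,8R)-8-[(diisopropylcarbamoyl)oxy]-6,10,10-trimethyldodeca-1,5,11-trien-2-yl trifluoromethanesulfonate, via potassium enolate 11 (not isolated)
Conditions: KN(SiMe3)2, THF, −78 °C; then PhNTf2, −78 → 0 °C
Reagents that add atoms: N-phenylbis(trifluoromethanesulfonimide), O=S(=O)(N(c1ccccc1)S(=O)(=O)C(F)(F)F)C(F)(F)F
Why: Kinetic deprotonation of the methyl ketone by the bulky amide base occurs at CH3, and O-triflation of that enolate gives the 1,1-disubstituted enol triflate whose CH2 becomes the exocyclic methylene; the carbamate and the stereocentre are not touched.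

**Step 8**
Reactants: 12 (5E,8R)-8-[(diisopropylcarbamoyl)oxy]-6,10,10-trimethyldodeca-1,5,11-trien-2-yl trifluoromethanesulfonate
Product: 13 (1R,3E,8E)-3,10,10-trimethyl-7-methylidenecycloundeca-3,8-dien-1-yl N,N-diisopropylcarbamate
Conditions: Pd(OAc)2 (20 mol %), PPh3 (40 mol %), K2CO3, MeCN, 80 °C, 0.002 M, syringe-pump addition
Reagents that add atoms: none
Why: Intramolecular Heck macrocyclisation, in which the alkenylpalladium formed by oxidative addition of the triflate to zerovalent palladium adds to the unhindered CH2 terminus of the vinyl group; the adjacent quaternary carbon blocks the other regiochemistry and leaves only one set of β-hydrogens, so syn β-hydride elimination can give only the (E)-CH=CH conjugated to the exocyclic methylene, and high dilution favours the 11-membered ring.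

**Step 9**
Reactants: 13 (1R,3E,8E)-3,10,10-trimethyl-7-methylidenecycloundeca-3,8-dien-1-yl N,N-diisopropylcarbamate
Product: 14 (1R,3E,8E)-3,10,10-trimethyl-7-methylidenecycloundeca-3,8-dien-1-ol
Conditions: LiAlH4, THF, reflux
Reagents that add atoms: none
Why: Hydride reduction of the carbamate carbonyl releases the alkoxide without breaking the C1–O bond, so the R configuration is retained, and the unactivated diene is not reduced.

**Step 10**
Reactants: 14 (1R,3E,8E)-3,10,10-trimethyl-7-methylidenecycloundeca-3,8-dien-1-ol; 15 4-hydroxy-3-methoxybenzoic acid (vanillic acid)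
Product: 16 (1S,3E,8E)-3,10,10-trimethyl-7-methylidenecycloundeca-3,8-dien-1-yl 4-hydroxy-3-methoxybenzoate
Conditions: PPh3, DIAD, THF, 0 °C → rt
Reagents that add atoms: none
Why: Mitsunobu esterification, in which the carboxylate displaces the alkoxyphosphonium by SN2 and inverts C1 from R to S, while the much more acidic CO2H (pKa about 4.5) reacts in preference to the phenol (pKa about 9.5), so no phenol protection is needed.

## Compound list

1 | 6-methylhept-5-en-2-one (sulcatone) | CC(=O)CCC=C(C)C | starting material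
2 | 2-methyl-2-(4-methylpent-3-en-1-yl)-1,3-dioxolane | CC(C)=CCCC1(C)OCCO1 | intermediate
3 | (2E)-2-methyl-5-(2-methyl-1,3-dioxolan-2-yl)pent-2-en-1-ol | OC/C(C)=C/CCC1(C)OCCO1 | intermediate
4 | 2-[(3E)-5-bromo-4-methylpent-3-en-1-yl]-2-methyl-1,3-dioxolane | BrC/C(C)=C/CCC1(C)OCCO1 | intermediate
5 | methyl 3,3-dimethylpent-4-enoate | COC(=O)CC(C)(C)C=C | starting material
6 | 3,3-dimethylpent-4-en-1-ol | OCCC(C)(C)C=C | intermediate
7 | 3,3-dimethylpent-4-en-1-yl N,N-diisopropylcarbamate | C=CC(C)(C)CCOC(=O)N(C(C)C)C(C)C | intermediate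
8 | [(1R)-1-[(diisopropylcarbamoyl)oxy]-3,3-dimethylpent-4-en-1-yl]lithium, (+)-sparteine complex (ligand not drawn) | C=CC(C)(C)C[C@H](OC(=O)N(C(C)C)C(C)C)[Li] | intermediate
9 | (5R,7E)-3,3,7-trimethyl-10-(2-methyl-1,3-dioxolan-2-yl)deca-1,7-dien-5-yl N,N-diisopropylcarbamate | C=CC(C)(C)C[C@H](OC(=O)N(C(C)C)C(C)C)C/C(C)=C/CCC1(C)OCCO1 | intermediate
10 | (5R,7E)-3,3,7-trimethyl-11-oxododeca-1,7-dien-5-yl N,N-diisopropylcarbamate | C=CC(C)(C)C[C@H](OC(=O)N(C(C)C)C(C)C)C/C(C)=C/CCC(C)=O | intermediate
11 | potassium (5E,8R)-8-[(diisopropylcarbamoyl)oxy]-6,10,10-trimethyldodeca-1,5,11-trien-2-olate | C=CC(C)(C)C[C@H](OC(=O)N(C(C)C)C(C)C)C/C(C)=C/CCC(=C)[O-].[K+] | intermediate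
12 | (5E,8R)-8-[(diisopropylcarbamoyl)oxy]-6,10,10-trimethyldodeca-1,5,11-trien-2-yl trifluoromethanesulfonate | C=CC(C)(C)C[C@H](OC(=O)N(C(C)C)C(C)C)C/C(C)=C/CCC(=C)OS(=O)(=O)C(F)(F)F | intermediate
13 | (1R,3E,8E)-3,10,10-trimethyl-7-methylidenecycloundeca-3,8-dien-1-yl N,N-diisopropylcarbamate | C=C1/C=C/C(C)(C)C[C@H](OC(=O)N(C(C)C)C(C)C)C/C(C)=C/CC1 | intermediate
14 | (1R,3E,8E)-3,10,10-trimethyl-7-methylidenecycloundeca-3,8-dien-1-ol | C=C1/C=C/C(C)(C)C[C@H](O)C/C(C)=C/CC1 | intermediate
15 | 4-hydroxy-3-methoxybenzoic acid (vanillic acid) | COc1cc(C(=O)O)ccc1O | starting material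
16 | (1S,3E,8E)-3,10,10-trimethyl-7-methylidenecycloundeca-3,8-dien-1-yl 4-hydroxy-3-methoxybenzoate | C=C1/C=C/C(C)(C)C[C@@H](OC(=O)c2ccc(O)c(OC)c2)C/C(C)=C/CC1 | target

## Step count and risks

Total step count: 10.
Longest linear sequence: 8 steps (1 → 16 through steps 1, 2, 3, 6, 7, 8, 9, 10).

**Step 6 (alkylation of the lithiated carbamate).** The organolithium 8 may attack bromide 4 in the SN2′ sense, eliminate HBr, or lose enantiomeric purity through electron transfer. The fallback makes the same bond by a boron-ate 1,2-migration instead of a displacement at carbon; it sets out from 4 and comes back to the route at 9. B2pin2 with Pd2(dba)3 (cat.) in DMSO at 50 °C turns 4 into 4,4,5,5-tetramethyl-2-[(2E)-2-methyl-5-(2-methyl-1,3-dioxolan-2-yl)pent-2-en-1-yl]-1,3,2-dioxaborolane F1. Organolithium 8, made as in step 6, adds to boron at −78 °C to give the lithium boronate complex F2. On warming to reflux in Et2O this expels the carbamate with 1,2-shift of the allyl group and gives the secondary pinacol boronic ester F3. NaOH/H2O2 oxidises it with retention to the homoallylic alcohol F4, which has the same R configuration as 9. CbCl, NaH, THF at reflux re-forms carbamate 9, which is hydrolysed to 10 as before.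

**Step 8 (Heck closure of the 11-membered ring).** Ring strain may let oligomerisation or diene isomerisation by palladium hydride win. The fallback closes the same C7–C8 bond by transmetalation and reductive elimination instead of carbopalladation; it sets out from 10 and comes back at 13. A boryl-Heck reaction on the terminal alkene of 10 (B-chlorocatecholborane, Pd2(dba)3, P(t-Bu)(3,5-(t-Bu)2C6H3)2, LiOTf, Cy2NMe, PhCF3, 70 °C) gives the (E)-alkenyl catechol boronate F5. Pinacol/Et3N in the same flask converts it into the (E)-alkenyl pinacol boronate F6. KN(SiMe3)2 then PhNTf2 give, through the potassium enolate F7, the boryl enol triflate F8. Suzuki–Miyaura macrocyclisation (Pd(PPh3)4, Cs2CO3, THF/H2O, 60 °C, 0.002 M) then delivers 13.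

**Step 10 (Mitsunobu with a phenolic acid on a medium-ring alcohol).** Elimination to a triene or reaction at the phenol may compete. The fallback separates activation from displacement; it sets out from 14 and comes back at 16. MsCl, Et3N, CH2Cl2 at 0 °C gives (1R,3E,8E)-3,10,10-trimethyl-7-methylidenecycloundeca-3,8-dien-1-yl methanesulfonate F9. Vanillic acid 15 with CsHCO3 in DMF at 50 °C then displaces the mesylate by SN2 with inversion; only the carboxylate is ionised under these conditions, so 16 forms directly.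

## Further compounds

F1 | step 6 | 4,4,5,5-tetramethyl-2-[(2E)-2-methyl-5-(2-methyl-1,3-dioxolan-2-yl)pent-2-en-1-yl]-1,3,2-dioxaborolane | CC1(C)OB(C/C(C)=C/CCC2(C)OCCO2)OC1(C)C
F2 | step 6 | lithium boronate complex of 8 with F1 | [Li+].C=CC(C)(C)C[C@H](OC(=O)N(C(C)C)C(C)C)[B-]1(C/C(C)=C/CCC2(C)OCCO2)OC(C)(C)C(C)(C)O1
F3 | step 6 | 4,4,5,5-tetramethyl-2-[(5R,7E)-3,3,7-trimethyl-10-(2-methyl-1,3-dioxolan-2-yl)deca-1,7-dien-5-yl]-1,3,2-dioxaborolane | C=CC(C)(C)C[C@H](B1OC(C)(C)C(C)(C)O1)C/C(C)=C/CCC1(C)OCCO1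
F4 | step 6 | (5R,7E)-3,3,7-trimethyl-10-(2-methyl-1,3-dioxolan-2-yl)deca-1,7-dien-5-ol | C=CC(C)(C)C[C@H](O)C/C(C)=C/CCC1(C)OCCO1
F5 | step 8 | (1E,5R,7E)-1-(1,3,2-benzodioxaborol-2-yl)-3,3,7-trimethyl-11-oxododeca-1,7-dien-5-yl N,N-diisopropylcarbamate | c1ccc2OB(/C=C/C(C)(C)C[C@H](OC(=O)N(C(C)C)C(C)C)C/C(C)=C/CCC(C)=O)Oc2c1
F6 | step 8 | (1E,5R,7E)-3,3,7-trimethyl-11-oxo-1-(4,4,5,5-tetramethyl-1,3,2-dioxaborolan-2-yl)dodeca-1,7-dien-5-yl N,N-diisopropylcarbamate | CC1(C)OB(/C=C/C(C)(C)C[C@H](OC(=O)N(C(C)C)C(C)C)C/C(C)=C/CCC(C)=O)OC1(C)C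
F7 | step 8 | potassium (5E,8R,11E)-8-[(diisopropylcarbamoyl)oxy]-6,10,10-trimethyl-12-(4,4,5,5-tetramethyl-1,3,2-dioxaborolan-2-yl)dodeca-1,5,11-trien-2-olate | CC1(C)OB(/C=C/C(C)(C)C[C@H](OC(=O)N(C(C)C)C(C)C)C/C(C)=C/CCC(=C)[O-])OC1(C)C.[K+]
F8 | step 8 | (5E,8R,11E)-8-[(diisopropylcarbamoyl)oxy]-6,10,10-trimethyl-12-(4,4,5,5-tetramethyl-1,3,2-dioxaborolan-2-yl)dodeca-1,5,11-trien-2-yl trifluoromethanesulfonate | CC1(C)OB(/C=C/C(C)(C)C[C@H](OC(=O)N(C(C)C)C(C)C)C/C(C)=C/CCC(=C)OS(=O)(=O)C(F)(F)F)OC1(C)C
F9 | step 10 | (1R,3E,8E)-3,10,10-trimethyl-7-methylidenecycloundeca-3,8-dien-1-yl methanesulfonate | C=C1/C=C/C(C)(C)C[C@H](OS(C)(=O)=O)C/C(C)=C/CC1
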